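(The runs are simulated from invented constants; scatter was added.)

Which flask, autumn or winter, ends with the higher share of Q among what has become Q or Z?

common to all: L 2.3 mM (held)
- larch: E 24 mM; run made earlier
- autumn: E 22 mM; time 1.0 h
- winter: E 60 mM; time 1.5 h

larch run (percent of the E charged)

| time / min | Q / % | Z / % |
|---|---|---|
| 2.50 | 5.1 | 0.1 |
| 8.00 | 15.3 | 1.4 |
| 12.0 | 21.4 | 4.0 |
| 20.0 | 29.2 | 12.7 |
| 30.0 | 33.7 | 22.8 |
| 40.0 | 36.4 | 35.3 |

(standard deviation of a reading: 1 percentage point)

- at the start none of L is in solution

* the flask that ends with the higher share of Q in all that became Q or Z, or "neither" when 2 percentage points or less lies between them (autumn / winter / neither)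
* share of Q in all that became Q or Z, autumn
* share of Q in all that became Q or Z, winter

In the larch run Z lags behind Q, so Z is taken as made from Q. Between 20.0 min and 40.0 min Z gains 23 percentage points around a Q of 33.7%, which reads as 0.0335 min⁻¹. This is the ageing rate of Q, kZ, the fraction of the standing Q that turns to Z per unit time. Taken as first order, it serves autumn and winter alike, and the length of a run in ages is x = kZ·t: 2.01 for autumn, 3.02 for winter.

The share of Q (the selectivity) then rests on when Q was born. If all Q is born at the start, the share is exp(−x): 13.4% in autumn, 4.89% in winter. If Q is born steadily to the last minute, the share is the mean of that decay, (one minus exp(−x))/x: 43.1% and 31.5%. New Q, counted as Q plus Z, comes in the larch run faster up to 20.0 min than after it, so autumn and winter are each expected to lie between their two figures, nearer the steady end. The reckoning here is that autumn ends higher than winter, each a little under its steady figure.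

The forecast differs: winter higher, with autumn at 36% (29% to 43%) and winter at 52% (41% to 62%), on the ground that “the Q share depends essentially on E conversion”.

The flasks give 36.4% for autumn and 29.0% for winter, so autumn ends higher. Autumn stands lower than its steady figure of 43.1% and winter lower than its 31.5%, and each stands higher than its figure for Q born at the start.

    E + D → Q (k = 0.340 M⁻¹ s⁻¹)
    Q ⇌ Z (K = 6.00, k = 6.30 × 10⁻⁴ s⁻¹)
    L ⇌ D, rate k3*(csat - [D]) (kL = 0.00950 s⁻¹)

In winter Q has a half-life of 0.31 h by the forward step to Z, shorter than the 1.5 h run, and at the end Q is made at 0.696 of the rate at which it is used up, each step taken net. Winter ends with 11% of E left, close to the 13% of autumn, yet with the lower share. Read earlier, at 50 min, winter has x = 1.68, and kZ gives a steady-feed share of 48.4%; winter stands there at 46.7%.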